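(The runs are simulated with made-up constants, and the scatter is random.)

After the second minute both earlier runs went slowly: in the noon run D fell from 38 % at 2.50 min to 26 % at 10.0 min. So I reckoned from the charge of G, not from a rate.

| flask | D | Q | G | E | X | remark | time |
|---|---|---|---|---|---|---|---|
| noon | 10 mM | 10 mM | 0.80 equiv | 4.8 mol% | 1.3 mM | run made earlier |  |
| dawn | 10 mM | 10 mM | 0.80 equiv | 11 mol% | 1.3 mM | run made earlier |  |
| flask | 10 mM | 10 mM | 0.800 equiv | 7.2 mol% | 1.3 mM |  | 12 min |

| run | time / min | Q / % | D / % |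
|---|---|---|---|
| noon | 0.833 | 50 | 45 |
| noon | 1.33 | 44 | 39 |
| noon | 2.00 | 45 | 38 |
| noon | 2.50 | 44 | 38 |
| noon | 4.00 | 45 | 35 |
| noon | 6.00 | 44 | 32 |
| noon | 10.0 | 40 | 26 |
| dawn | 0.500 | 48 | 42 |
| dawn | 1.33 | 45 | 40 |
| dawn | 2.50 | 41 | 32 |
| dawn | 4.00 | 45 | 29 |
| dawn | 6.00 | 40 | 29 |
| dawn | 8.00 | 38 | 24 |
| dawn | 10.0 | 37 | 22 |

(readings scatter by 2 percentage points)

- whether the excess of Q over D among what is left of the two reaches 99 % by 12 min (yes / no)
- the highest excess of Q over D among what is left of the two up to 12 min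

- E is single-handed; D and Q are mirror images of each other, charged as a racemate, each of them at the stated concentration
- candidate steps: 2 E <-> Z; G <-> J; G + E + Q -> E + Zo; E + X <-> EX; G + E + D -> E + Wu

1. D and Q compete for the same G and E, so I expected the logarithm of the part of D left, over that of the part of Q left, to stay constant. The last readings gave 2.93 at noon and 2.73 at dawn. Their mean, 2.83, is my selectivity factor s.

2. G is the limiting reagent: it can convert a share c = 40.0 % of D and Q together. The parts left, y of Q and d of D, then sum to 1.20. I took the flask, its E lying between the two runs, to reach c by 12 min.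

3. The split at the start gave y = 0.791. I then put the mean of D/Q between start and end at 0.758, and s times that mean gave y = 0.746.

4. That mean was the weak link: y^s gives d = 0.436, but the sum demands 0.454. One Newton step on y + y^s = 1.20 gave y = 0.753. The excess (y − d)/(y + d) came to 25.4 %, far below 99 %.

The forecast, working from decay rates, said no and 26 %, adding that “the highest value falls at the end”. My figure from the charge of G is 25.4 %.

    2 E ⇌ Z (K = 1600 M⁻¹, k = 38.0 M⁻¹ s⁻¹)
    G ⇌ J (K = 0.750, k = 0.0400 s⁻¹)
    G + E + Q → E + Zo (k = 680 M⁻² s⁻¹)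
    E + X ⇌ EX (K = 250 M⁻¹, k = 430 M⁻¹ s⁻¹)
    G + E + D → E + Wu (k = 2100 M⁻² s⁻¹)

The flask gave no and a top of 24.2 %, below my 25.4 %. At 12.0 min G stood at 4.93 % of its charge and J at 0.312 mM, with Wu and Zo together at 36.5 % against c = 40.0 %. For the neighbouring flask with 0.320 equiv of G, the same s gave c = 16.0 %, y = 0.911 and an excess of 8.45 %. That flask's simulated top was 8.62 %.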